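**Retrosynthetic overview**
- The target, 3-nonadecylcyclohex-2-en-1-one, is cut at the single bond between ring C3 and the first chain carbon.
- Polarity at C3 is inverted: the ring piece is a β-acylvinyl anion (sp2 homoenolate, d3), realised as a β-zincated cyclohexenone. The chain piece is 1-bromononadecane, so two natively electrophilic carbons are joined.
- The zinc reagent comes from 3-iodocyclohex-2-en-1-one by zinc insertion, and that from cyclohexane-1,3-dione by deoxy-iodination.
- Ring order: the only ring, the six-membered carbocycle, is bought intact; no ring is formed.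

Assumption: the target SMILES has no stereocentre and no stereogenic double bond (the C=C is endocyclic), so the compound is achiral and is made as that single achiral species.

**Route**

Step 1
Reactants: 1 cyclohexane-1,3-dione
Product: 2 3-iodocyclohex-2-en-1-one
Conditions: PPh3 (1.1 equiv), I2 (1.1 equiv), Et3N (1.1 equiv), MeCN, 0 °C to rt, 12 h, dark
Reagents that add atoms: iodine, II
Why: Deoxy-iodination of a cyclic 1,3-diketone (vinylogous Appel reaction): Ph3P–I+ activates the enol oxygen as an enol oxyphosphonium salt, iodide adds at the β-carbon and Ph3P=O leaves by addition–elimination; no stereocentre is formed.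

Step 2
Reactants: 2 3-iodocyclohex-2-en-1-one (1.4 equiv); 3 1-bromononadecane (1.0 equiv)
Product: 5 3-nonadecylcyclohex-2-en-1-one, via (3-oxocyclohex-1-en-1-yl)zinc iodide 4 (not isolated)
Conditions: Zn dust (act. cat. BrCH2CH2Br/TMSCl), THF, 25 °C, 1 h; then cannulate onto 3, Pd2(dba)3 (2 mol%), PCyp3 (8 mol%), N-methylimidazole (1.2 equiv), THF/NMP 2:1, 80 °C, 14 h
Reagents that add atoms: none
Why: Proposed new method: zinc inserts into the electron-poor C(sp2)–I bond of 2 to give 4, a β-acylvinyl anion equivalent whose C–Zn σ-bond is orthogonal to the enone π-system, so it cannot enolise or self-add; Pd(0)/PCyp3 then adds oxidatively (SN2-type) to the primary C–Br bond of 3, NMI-activated 4 transmetalates, and alkyl–alkenyl reductive elimination outruns β-hydride elimination with this bulky electron-rich phosphine; the closest known reactions are the Negishi cross-coupling of unactivated primary alkyl bromides with alkenylzinc halides under Pd/trialkylphosphine/NMI catalysis and the Cu- and Pd-mediated couplings of β-zincated enones with allylic, acyl and alkenyl halides; no stereocentre is formed, and the double bond stays at C2=C3 because the metal sits on C3 throughout.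

**Compound list**
1 | cyclohexane-1,3-dione | O=C1CCCC(=O)C1 | starting material
2 | 3-iodocyclohex-2-en-1-one | O=C1C=C(I)CCC1 | intermediate
3 | 1-bromononadecane | CCCCCCCCCCCCCCCCCCCBr | starting material
4 | (3-oxocyclohex-1-en-1-yl)zinc iodide [3-(iodozincio)cyclohex-2-en-1-one] | O=C1C=C([Zn]I)CCC1 | intermediate (not isolated)
5 | 3-nonadecylcyclohex-2-en-1-one | CCCCCCCCCCCCCCCCCCCC1=CC(=O)CCC1 | target

**Totals**
Total step count: 2
Longest linear sequence: 2 steps (1 → 2 → 5; 3 enters in step 2)

**Steps most likely to fail**
The route has only two steps. Step 2 holds two separate operations with their own failure modes, so three risks are listed.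

1. Step 2, palladium coupling stage. The electron-poor alkenylzinc 4 may transmetalate slowly, giving 1-nonadecene by β-hydride elimination, or 4 may homocouple. The fallback drops the catalytic coupling for a sulfone-stabilised carbanion alkylation with the same polarity at C3. It sets out from 3 and comes back to the route at 5.
 - Purchased cyclohex-2-en-1-one F1 takes up sodium benzenesulfinate (PhSO2Na, AcOH, EtOH/H2O, rt) in a conjugate addition to give racemic 3-(phenylsulfonyl)cyclohexan-1-one F2.
 - Ketalisation (ethylene glycol, cat. TsOH, toluene, Dean–Stark) gives racemic 7-(phenylsulfonyl)-1,4-dioxaspiro[4.5]decane F3.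
 - Its α-sulfonyl carbanion (n-BuLi, THF/HMPA, −78 °C) is alkylated by 3 (−78 °C to rt) to give racemic 7-nonadecyl-7-(phenylsulfonyl)-1,4-dioxaspiro[4.5]decane F4.
 - Aqueous HCl/THF unmasks 3-nonadecyl-3-(phenylsulfonyl)cyclohexan-1-one F5, which is not isolated; DBU (CH2Cl2, rt) removes benzenesulfinate by E1cB elimination to give 5.

2. Step 2, zinc insertion stage. The insertion may be incomplete, or 4 may be lost by protonation to cyclohexenone or by reductive dimerisation. The fallback replaces the in-flask zinc reagent with an isolable tin-based β-acylvinyl anion equivalent. It sets out from 2 and comes back at 5.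
 - Stannylation of 2 (Me3SnSnMe3, cat. Pd(PPh3)4, toluene, 90 °C) gives 3-(trimethylstannyl)cyclohex-2-en-1-one F6, which can be purified and stored.
 - Fluoride-promoted alkyl Stille coupling of F6 with 3 ([(allyl)PdCl]2, P(t-Bu)2Me, Me4NF, 3 Å MS, THF, rt) gives 5.

3. Step 1. Compound 2 is light- and moisture-sensitive (it hydrolyses back to 1) and can be hard to free from Ph3P=O. The fallback avoids phosphorus and goes through the more robust chloride. It sets out from 1 and comes back at 2.
 - Oxalyl chloride (cat. DMF, CH2Cl2, 0 °C to rt) converts 1 into 3-chlorocyclohex-2-en-1-one F7, which is distillable.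
 - Halide exchange by addition–elimination (NaI, cat. TFA, acetone, reflux, driven by precipitation of the chloride salt) gives 2.

**Further compounds**
F1 | step 2 | cyclohex-2-en-1-one (purchased) | O=C1C=CCCC1
F2 | step 2 | 3-(phenylsulfonyl)cyclohexan-1-one (racemic) | O=C1CCCC(C1)S(=O)(=O)c1ccccc1
F3 | step 2 | 7-(phenylsulfonyl)-1,4-dioxaspiro[4.5]decane (racemic) | O=S(=O)(c1ccccc1)C1CCCC2(C1)OCCO2
F4 | step 2 | 7-nonadecyl-7-(phenylsulfonyl)-1,4-dioxaspiro[4.5]decane (racemic) | CCCCCCCCCCCCCCCCCCCC1(CCCC2(C1)OCCO2)S(=O)(=O)c1ccccc1
F5 | step 2 | 3-nonadecyl-3-(phenylsulfonyl)cyclohexan-1-one (racemic, not isolated) | CCCCCCCCCCCCCCCCCCCC1(CCCC(=O)C1)S(=O)(=O)c1ccccc1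
F6 | step 2 | 3-(trimethylstannyl)cyclohex-2-en-1-one | C[Sn](C)(C)C1=CC(=O)CCC1
F7 | step 1 | 3-chlorocyclohex-2-en-1-one | O=C1C=C(Cl)CCC1
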